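The easy mistake with an order taken at fixed conversion is to treat two flasks as equally old when they arrive there, though the one with more catalyst arrives sooner.

the same everywhere: substrate 17 mM

|  | partner | free catalyst | remark |
|---|---|---|---|
| ash | 0.25 equiv | 10 mol% | run made earlier |
| alder | 1 equiv | 10 mol% | run made earlier |
| cedar | 0.50 equiv | 20 mol% | run made earlier |
| flask | 0.500 equiv | 10 mol% |  |

- ash (time / min: product / %, substrate / %): 6.00: 10.7, 85.8; 12.0: 15.8, 81.1; 20.0: 18.1, 78.7; 25.0: 19.6, 77.1; 30.0: 20.8, 76.3; 40.0: 20.4, 75.9
- alder (time / min: product / %, substrate / %): 2.50: 19.1, 76.9; 8.00: 36.1, 60.0; 15.0: 45.6, 48.9; 20.0: 51.4, 43.5; 30.0: 56.6, 37.2; 40.0: 59.9, 33.6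
- cedar (time / min: product / %, substrate / %): 8.00: 27.9, 64.0; 15.0: 32.9, 57.6; 25.0: 34.4, 55.5; 30.0: 35.0, 55.0; 40.0: 35.1, 54.2

(scatter of a reading: 0.5 percentage points)

- what is bound to the catalyst counts as converted

- apparent order in free catalyst when 20 % of the substrate are converted (percent change of the rate of making product for one percent more free catalyst charged)

Substrate plus product fall short of the charge, and bound material is missing from both readings, so this shortfall is material held on catalyst, whether as substrate or as product, which these readings cannot tell apart. In the ash run at 20.0 min, the shortfall divided by the loading gives a held share of 32.0 % of the catalyst.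

Two chemists dispute the flask. The first says this pool is simply filled, so the rate follows free catalyst and the order stays near one.

The second, whose reckoning I commit to, counts time. The holding time, the pool divided by the throughput of product, comes from the alder run: the shortfall at 2.50 min over the product rate of the next interval gives 1.29 min.

The flask has half the partner of the alder run, so I take about half the rate. Scaling the alder run's first reading then puts 20 % conversion at 4.33 min, or 3.35 holding times. With twice the catalyst it would take half as many.

If the pool fills as one minus the exponential of that count, the free share goes from 69.1 % to 74.0 %. Taken over that doubling, not the one percent asked, the order is roughly 1.10.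

The forecast takes the first side with 1.03, range 0.85 to 1.2, on the ground that “More catalyst holds more product”.

The simulation gives 1.2, higher than my 1.10.

    substrate + free catalyst ⇌ catalyst intermediate A (K = 18.0 M⁻¹, k = 250 M⁻¹ min⁻¹)
    crystals ⇌ released group, rate k2*(cs2 - [released group]) while solid is left; crystals form when [released group] > cs2 (solubility = 8.30 mM, k = 14.0 min⁻¹)
    partner + catalyst intermediate A ⇌ catalyst intermediate B (K = 5100 M⁻¹, k = 690 M⁻¹ min⁻¹)
    catalyst intermediate B ⇌ released group + catalyst intermediate C (K = 0.00610 M, k = 34.0 min⁻¹)
    catalyst intermediate C ⇌ free catalyst + product (K = 0.0170 M, k = 16.0 min⁻¹)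
    partner ⇌ dormant form (K = 1.10, k = 0.350 min⁻¹)

The flask reached 20 % conversion at 4.20 min, which is 3.26 of the holding times read from the alder run, with 66.3 % of its catalyst free, while the filled pool has its region in the ash run, whose shortfall reads 3.1 percentage points at 12.0 min and 3.2 points at 20.0 min, or 15.5 such holding times. In the flask, catalyst intermediate C and free catalyst plus product relax with a half-life of 1.81 s at 50.0 min, far shorter than the holding time. At 50.0 min the flask holds 19.3 % of its catalyst as catalyst intermediate C beside 50.3 % as free catalyst, the resting state, with product at 38.3 %.

The readings stem from a simulated flask with made-up constants.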